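The target is cut at C4′–C5′ and C10′–C9′, the two ring bonds of the right decalin. Rings A′ and B′, with their methyls on C4′, C10′ and C8′, form a head-to-tail triprenyl unit (C12/C4′–C3′–C2′, C1′–C10′–C5′–C6′, C7′–C8′–C9′–C11′). One Lewis-acid cascade from a C3′–C4′ epoxide therefore closes both rings, sets C4′, C5′, C10′ and C9′, and ends as the C7′=C8′ alkene. The precursor is a linear epoxy diene: the cis (3′S,4′R) epoxide from a Z alkene, two E trisubstituted alkenes, a 2,5-dimethoxybenzyl terminus, and the manool-derived left decalin carried as its C8 ketone.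

Key step: step 13

Assumption: the target is taken as the free bis(hydrogen sulfate) as drawn; it is liberated from its pyridinium salt by cation exchange in the last step and would be stored as a salt (labdane numbering is used for the left half, with C13 = C4′, C14 = C3′, C15 = C2′).

Step 1
Reactants: 1 manool
Product: 2 14,15-dinorlabd-8(17)-en-13-one
Conditions: KMnO4, MgSO4, acetone/H2O, 0 °C → rt
Reagents that add atoms: none
Why: Permanganate should cleave the monosubstituted vinyl carbinol to the methyl ketone (oxidative degradation of a tertiary allylic alcohol), the hindered 1,1-disubstituted C8 methylene reacting far more slowly and no stereocentre being touched.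

Step 2
Reactants: 2 14,15-dinorlabd-8(17)-en-13-one
Product: 6 methyl 5-[(1S,4aS,8aS)-5,5,8a-trimethyl-2-methylidenedecahydronaphthalen-1-yl]pent-2-ynoate, via lithium enolate 3 (not isolated), via enol phosphate 4 (not isolated), via lithium acetylide 5 (not isolated)
Conditions: LiN(i-Pr)2, THF, −78 °C; ClP(O)(OEt)2, −78 °C → rt; LiN(i-Pr)2 (2.3 equiv), −78 °C → rt; ClCO2Me (excess), −78 → 0 °C
Reagents that add atoms: methyl chloroformate COC(=O)Cl
Why: Kinetic deprotonation on the methyl side, O-phosphorylation and base-induced elimination (methyl ketone to terminal alkyne through the enol phosphate) should give the acetylide, which is C-acylated by the chloroformate in the same flask.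

Step 3
Reactants: 6 methyl ynoate
Product: 7 methyl (13Z)-labda-8(17),13-dien-15-oate
Conditions: Me2CuLi (from MeLi and CuI), THF, −78 °C; MeOH, −78 °C
Reagents that add atoms: lithium dimethylcuprate [Li+].C[Cu-]C
Why: Cuprate conjugate addition to the alkynoate is a syn carbometalation, so protonation at −78 °C should leave the new methyl trans and C12 cis to the ester carbon (Z), the geometry that later makes C12 axial on C4′.

Step 4
Reactants: 7 methyl (13Z)-labda-8(17),13-dien-15-oate
Product: 8 (13Z)-labda-8(17),13-dien-15-ol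
Conditions: i-Bu2AlH, CH2Cl2, −78 → 0 °C; aqueous potassium sodium tartrate
Reagents that add atoms: none
Why: 1,2-Reduction of the conjugated ester by the aluminium hydride should give the allylic alcohol without touching either alkene or the Z geometry.

Step 5
Reactants: 8 (13Z)-labda-8(17),13-dien-15-ol
Product: 9 (13R,14S)-13,14-epoxylabd-8(17)-en-15-ol
Conditions: Ti(OiPr)4 (10 mol%), L-(+)-diethyl tartrate (12 mol%), t-BuOOH, 4 Å molecular sieves, CH2Cl2, −20 °C
Reagents that add atoms: tert-butyl hydroperoxide CC(C)(C)OO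
Why: Sharpless asymmetric epoxidation should deliver oxygen only to the alkene of the allylic alcohol and, with the L-(+)-tartrate, to the face that gives C3′ (S) and C4′ (R), as expected for Z-3-methyl allylic alcohols; the C8 methylene has no directing hydroxyl.

Step 6
Reactants: 9 (13R,14S)-13,14-epoxylabd-8(17)-en-15-ol
Product: 11 (13R,14S)-13,14-epoxy-15-hydroxy-17-norlabdan-8-one, via ozonide 10 (not isolated)
Conditions: O3, CH2Cl2, −78 °C; PPh3, −78 °C → rt
Reagents that add atoms: ozone [O-][O+]=O
Why: Ozonolysis of the only alkene left, with phosphine reduction of the ozonide, should unmask the C8 ketone while the epoxide, the alcohol and the equatorial (stable) C9 side chain stay as they are.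

Step 7
Reactants: 11 (13R,14S)-13,14-epoxy-15-hydroxy-17-norlabdan-8-one
Product: 12 (13R,14R)-13,14-epoxy-8-oxo-17-norlabdan-15-al
Conditions: Dess–Martin periodinane, NaHCO3 (buffer), CH2Cl2, 0 °C → rt
Reagents that add atoms: none
Why: Buffered Dess–Martin oxidation should convert the primary alcohol into the aldehyde without opening the trisubstituted epoxide or disturbing the oxirane CH (the C14 descriptor changes by priority only).

Step 8
Reactants: 13 2-bromo-1,4-dimethoxybenzene, 14 geranyl bromide
Product: 16 2-[(2E)-3,7-dimethylocta-2,6-dien-1-yl]-1,4-dimethoxybenzene, via aryllithium 15 (not isolated)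
Conditions: n-BuLi, THF, −78 °C; then 14, −78 → 0 °C
Reagents that add atoms: none
Why: Bromine–lithium exchange followed by SN2 alkylation of the aryllithium at the primary allylic bromide should attach the geranyl chain with the E alkene intact.

Step 9
Reactants: 16 2-geranyl-1,4-dimethoxybenzene
Product: 17 (2E,6E)-8-(2,5-dimethoxyphenyl)-2,6-dimethylocta-2,6-dien-1-ol
Conditions: SeO2 (10 mol%), t-BuOOH, salicylic acid (10 mol%), CH2Cl2, 0 °C → rt
Reagents that add atoms: tert-butyl hydroperoxide CC(C)(C)OO (oxygen relayed through SeO2)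
Why: SeO2-catalysed allylic oxidation (ene reaction, then [2,3] shift) should hydroxylate the E methyl group of the more accessible terminal alkene and give the E allylic alcohol, which becomes C1′.

Step 10
Reactants: 17 ω-hydroxy geranyl arene
Product: 19 [(2E,6E)-8-(2,5-dimethoxyphenyl)-2,6-dimethylocta-2,6-dien-1-yl]triphenylphosphonium bromide, via allylic bromide 18 (not isolated)
Conditions: CBr4, PPh3 (2.3 equiv), CH2Cl2, 0 °C; then MeCN, 60 °C
Reagents that add atoms: carbon tetrabromide BrC(Br)(Br)Br; triphenylphosphine c1ccc(cc1)P(c1ccccc1)c1ccccc1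
Why: Appel bromination followed by SN2 quaternisation of the primary allylic bromide by the excess phosphine should give the salt without allylic transposition.

Step 11
Reactants: 19 phosphonium bromide, 12 epoxy aldehyde
Product: 21 (3′S,4′R)-epoxy triene with the extra C1′=C2′ alkene, via phosphonium ylide 20 (not isolated)
Conditions: NaN(SiMe3)2, THF, −78 °C; then 12, −78 → 0 °C
Reagents that add atoms: none
Why: In this Wittig olefination the semi-stabilised allylic ylide should add to the aldehyde far faster than to the hindered C8 ketone, and the geometry of the new C1′=C2′ bond does not matter because it is saturated in the next step.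

Step 12
Reactants: 21 epoxy triene
Product: 22 epoxy diene precursor with (3′S,4′R) cis-epoxide, E C5′=C10′ and E C8′=C9′ alkenes, 2,5-dimethoxyphenyl on C11′ and C8 ketone
Conditions: 2-nitrobenzenesulfonylhydrazide, Et3N, CH2Cl2, rt
Reagents that add atoms: none
Why: Diimide formed in the flask transfers H2 in a concerted syn manner and should reduce the 1,2-disubstituted C1′=C2′ bond much faster than the trisubstituted alkenes (chemoselective diimide reduction), leaving epoxide and ketone untouched.

Step 13
Reactants: 22 epoxy diene precursor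
Product: 23 3′β-hydroxy tetracycle (C12 axial and β on C4′, 4′α-methyl, 5′α-H, 10′β-methyl, 9′β-CH2Ar, C7′=C8′) with C8 ketone and dimethoxyarene
Conditions: MeAlCl2 (3 equiv), CH2Cl2, −78 °C, short reaction time; Et3N, then MeOH/aqueous NaHCO3, −78 °C → rt
Reagents that add atoms: none
Why: MeAlCl2 coordinates the epoxide oxygen (further equivalents are taken up by the C8 ketone and the aryl ethers), the C4′–O bond ionises as C5′ of the first E alkene attacks C4′ anti to the departing oxygen, C9′ of the second E alkene traps the C10′ cation and the C8′ cation loses H7′; this is the known Lewis-acid epoxy-polyene cyclisation terminated by a trisubstituted alkene. Ring A′ closes 6-endo at the C5′=C10′ alkene (endo opening of the epoxide) through a chair, and ring B′ closes 6-endo at the C8′=C9′ alkene through a second chair. C4′ is set by inversion of the (3′S,4′R) cis-epoxide, which places C12 (cis to C2′ in the epoxide) axial and the methyl equatorial; C5′ and C10′ are set by antiperiplanar addition across the E C5′=C10′ bond (trans fusion), C9′ by the E C8′=C9′ bond (equatorial benzyl), and the absolute sense of folding by C3′, whose oxygen stays equatorial. The step needs loss of H7′ in preference to a methyl proton, to H9′ and to Friedel–Crafts capture by the arene: the axial H7′ is aligned with the empty orbital and unhindered, H9′ is shielded by the angular methyl and the benzyl group, and closure of a five-membered ring onto the single open ortho position should be slow at −78 °C, so the reaction is kept cold and short and is quenched with base instead of being equilibrated with acid. The C8 ketone cannot ionise and its neighbouring C9 centre already carries the equatorial side chain, so the left half is a spectator.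

Step 14
Reactants: 23 3′β-hydroxy tetracycle
Product: 24 O-(C3′) imidazole-1-carbothioate of 23
Conditions: 1,1′-thiocarbonyldiimidazole, DMAP, ClCH2CH2Cl, 70 °C
Reagents that add atoms: 1,1′-thiocarbonyldiimidazole S=C(n1ccnc1)n1ccnc1
Why: The equatorial secondary C3′ alcohol should be thioacylated under base-free conditions that leave the enolisable C8 ketone alone (first half of the Barton–McCombie deoxygenation).

Step 15
Reactants: 24 imidazole-1-carbothioate
Product: 25 3′-deoxy tetracycle with C8 ketone
Conditions: Bu3SnH, AIBN, toluene, 100 °C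
Reagents that add atoms: none
Why: In the Barton–McCombie radical deoxygenation the stannyl radical adds to C=S, the C3′–O bond fragments and the secondary radical is reduced by the tin hydride, which removes the C3′ centre; neither the alkene nor the ketone is placed to intercept the radical.

Step 16
Reactants: 25 3′-deoxy ketone
Product: 26 8β-hydroxy-8α-methyl tertiary alcohol (dimethyl ether of the target hydroquinone)
Conditions: MeMgBr, CeCl3 (anhydrous), THF, −78 → 0 °C
Reagents that add atoms: methylmagnesium bromide C[Mg]Br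
Why: The organocerium reagent should add to the hindered, enolisable ketone without deprotonating it, from the α face (equatorial attack) because the β face is blocked by the axial C10 methyl, which gives the equatorial methyl and the axial 8β-hydroxyl (carbonyl 1,2-addition).

Step 17
Reactants: 26 dimethyl ether
Product: 27 2-substituted 1,4-benzoquinone
Conditions: (NH4)2Ce(NO3)6, MeCN/H2O, 0 °C
Reagents that add atoms: water O
Why: Oxidative demethylation of the 1,4-dimethoxyarene by tetravalent cerium should give the quinone within minutes, faster than any reaction at the trisubstituted alkene or the tertiary alcohol.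

Step 18
Reactants: 27 quinone
Product: 28 hydroquinone
Conditions: Na2S2O4, THF/H2O, rt, under argon
Reagents that add atoms: none
Why: Dithionite is a mild two-electron reductant for quinones and should give the air-sensitive hydroquinone, which is taken on at once.

Step 19
Reactants: 28 hydroquinone
Product: 30 target bis(hydrogen sulfate), via bis(pyridinium) disulfate 29 (not isolated)
Conditions: SO3·pyridine, pyridine, rt; then sulfonic acid resin (H+ form), MeOH/H2O, 0 °C
Reagents that add atoms: sulfur trioxide–pyridine complex [O-]S(=O)(=O)[n+]1ccccc1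
Why: O-Sulfation of both phenols by the SO3 complex should be fast at room temperature while the axial, tertiary C8 alcohol is too hindered to react, and cold cation exchange frees the acid.

Compound list
1 | manool, (13R)-labda-8(17),14-dien-13-ol | C=C[C@](C)(O)CC[C@@H]1[C@@]2(C)CCCC(C)(C)[C@@H]2CCC1=C | starting material
2 | 14,15-dinorlabd-8(17)-en-13-one (methyl ketone, C5, C9, C10 as in manool) | CC(=O)CC[C@@H]1[C@@]2(C)CCCC(C)(C)[C@@H]2CCC1=C | intermediate
3 | lithium enolate of 2 on the methyl side | [Li]OC(=C)CC[C@@H]1[C@@]2(C)CCCC(C)(C)[C@@H]2CCC1=C | intermediate (not isolated)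
4 | diethyl enol phosphate of 2 (terminal C=CH2) | C=C(OP(=O)(OCC)OCC)CC[C@@H]1[C@@]2(C)CCCC(C)(C)[C@@H]2CCC1=C | intermediate (not isolated)
5 | lithium acetylide of the terminal alkyne from 2 | [Li]C#CCC[C@@H]1[C@@]2(C)CCCC(C)(C)[C@@H]2CCC1=C | intermediate (not isolated)
6 | methyl 5-[(1S,4aS,8aS)-5,5,8a-trimethyl-2-methylidenedecahydronaphthalen-1-yl]pent-2-ynoate | COC(=O)C#CCC[C@@H]1[C@@]2(C)CCCC(C)(C)[C@@H]2CCC1=C | intermediate
7 | methyl (13Z)-labda-8(17),13-dien-15-oate (C12 cis to the ester carbon) | COC(=O)/C=C(\CC[C@@H]1[C@@]2(C)CCCC(C)(C)[C@@H]2CCC1=C)C | intermediate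
8 | (13Z)-labda-8(17),13-dien-15-ol | OC/C=C(\CC[C@@H]1[C@@]2(C)CCCC(C)(C)[C@@H]2CCC1=C)C | intermediate
9 | (13R,14S)-13,14-epoxylabd-8(17)-en-15-ol (cis epoxide, C4′ R, C3′ S) | OC[C@@H]1O[C@]1(C)CC[C@@H]1[C@@]2(C)CCCC(C)(C)[C@@H]2CCC1=C | intermediate
10 | ozonide of 9 (spiro-1,2,4-trioxolane at C8, either spiro configuration) | OC[C@@H]1O[C@]1(C)CC[C@@H]1[C@@]2(C)CCCC(C)(C)[C@@H]2CCC12OCOO2 | intermediate (not isolated)
11 | (13R,14S)-13,14-epoxy-15-hydroxy-17-norlabdan-8-one | OC[C@@H]1O[C@]1(C)CC[C@@H]1[C@@]2(C)CCCC(C)(C)[C@@H]2CCC1=O | intermediate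
12 | (13R,14R)-13,14-epoxy-8-oxo-17-norlabdan-15-al (same spatial arrangement as 11) | O=C[C@@H]1O[C@]1(C)CC[C@@H]1[C@@]2(C)CCCC(C)(C)[C@@H]2CCC1=O | intermediate
13 | 2-bromo-1,4-dimethoxybenzene | COc1ccc(OC)c(Br)c1 | starting material
14 | geranyl bromide, (2E)-1-bromo-3,7-dimethylocta-2,6-diene | CC(C)=CCC/C(C)=C/CBr | starting material
15 | (2,5-dimethoxyphenyl)lithium | COc1ccc(OC)c([Li])c1 | intermediate (not isolated)
16 | 2-[(2E)-3,7-dimethylocta-2,6-dien-1-yl]-1,4-dimethoxybenzene | COc1ccc(OC)c(C/C=C(\C)CCC=C(C)C)c1 | intermediate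
17 | (2E,6E)-8-(2,5-dimethoxyphenyl)-2,6-dimethylocta-2,6-dien-1-ol | COc1ccc(OC)c(C/C=C(\C)CC/C=C(\C)CO)c1 | intermediate
18 | 2-[(2E,6E)-8-bromo-3,7-dimethylocta-2,6-dien-1-yl]-1,4-dimethoxybenzene | COc1ccc(OC)c(C/C=C(\C)CC/C=C(\C)CBr)c1 | intermediate (not isolated)
19 | [(2E,6E)-8-(2,5-dimethoxyphenyl)-2,6-dimethylocta-2,6-dien-1-yl]triphenylphosphonium bromide | COc1ccc(OC)c(C/C=C(\C)CC/C=C(\C)C[P+](c2ccccc2)(c2ccccc2)c2ccccc2)c1.[Br-] | intermediate
20 | phosphonium ylide of 19 (deprotonated at C1′) | COc1ccc(OC)c(C/C=C(\C)CC/C=C(\C)C=P(c2ccccc2)(c2ccccc2)c2ccccc2)c1 | intermediate (not isolated)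
21 | (3′S,4′R)-epoxy triene: precursor skeleton with an extra C1′=C2′ alkene (E/Z mixture), E C5′=C10′, E C8′=C9′, C8 ketone | COc1ccc(OC)c(C/C=C(\C)CC/C=C(\C)C=C[C@@H]2O[C@]2(C)CC[C@@H]2[C@@]3(C)CCCC(C)(C)[C@@H]3CCC2=O)c1 | intermediate
22 | epoxy diene precursor: (3′S,4′R) cis-epoxide, E C5′=C10′ and E C8′=C9′ alkenes, 2,5-dimethoxyphenyl on C11′, 17-nor-8-oxo left decalin | COc1ccc(OC)c(C/C=C(C)/CC/C=C(C)/CC[C@@H]2O[C@]2(C)CC[C@@H]2[C@@]3(C)CCCC(C)(C)[C@@H]3CCC2=O)c1 | intermediate
23 | 3′β-hydroxy tetracycle: C12 axial β and methyl α on C4′, 5′α-H, 10′β-methyl, 9′β-(2,5-dimethoxybenzyl), C7′=C8′, C8 ketone | CC1=CC[C@H]2[C@@](C)(CC[C@@H]3[C@@]4(C)CCCC(C)(C)[C@@H]4CCC3=O)[C@@H](O)CC[C@]2(C)[C@H]1Cc1cc(OC)ccc1OC | intermediate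
24 | O-(C3′) imidazole-1-carbothioate of 23 | CC1=CC[C@H]2[C@@](C)(CC[C@@H]3[C@@]4(C)CCCC(C)(C)[C@@H]4CCC3=O)[C@@H](OC(=S)n3ccnc3)CC[C@]2(C)[C@H]1Cc1cc(OC)ccc1OC | intermediate
25 | 3′-deoxy tetracycle with C8 ketone | CC1=CC[C@H]2[C@@](C)(CC[C@@H]3[C@@]4(C)CCCC(C)(C)[C@@H]4CCC3=O)CCC[C@]2(C)[C@H]1Cc1cc(OC)ccc1OC | intermediate
26 | 8β-hydroxy-8α-methyl tertiary alcohol, hydroquinone dimethyl ether | CC1=CC[C@H]2[C@@](C)(CC[C@@H]3[C@@]4(C)CCCC(C)(C)[C@@H]4CC[C@]3(C)O)CCC[C@]2(C)[C@H]1Cc1cc(OC)ccc1OC | intermediate
27 | 2-substituted 1,4-benzoquinone of the target skeleton | CC1=CC[C@H]2[C@@](C)(CC[C@@H]3[C@@]4(C)CCCC(C)(C)[C@@H]4CC[C@]3(C)O)CCC[C@]2(C)[C@H]1CC1=CC(=O)C=CC1=O | intermediate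
28 | hydroquinone of the target skeleton | CC1=CC[C@H]2[C@@](C)(CC[C@@H]3[C@@]4(C)CCCC(C)(C)[C@@H]4CC[C@]3(C)O)CCC[C@]2(C)[C@H]1Cc1cc(O)ccc1O | intermediate
29 | bis(pyridinium) salt of the target disulfate | CC1=CC[C@H]2[C@@](C)(CC[C@@H]3[C@@]4(C)CCCC(C)(C)[C@@H]4CC[C@]3(C)O)CCC[C@]2(C)[C@H]1Cc1cc(OS(=O)(=O)[O-])ccc1OS(=O)(=O)[O-].c1cc[nH+]cc1.c1cc[nH+]cc1 | intermediate (not isolated)
30 | CNP0471499.2, hydroquinone bis(hydrogen sulfate) | CC1=CC[C@H]2[C@@](C)(CC[C@@H]3[C@@]4(C)CCCC(C)(C)[C@@H]4CC[C@]3(C)O)CCC[C@]2(C)[C@H]1Cc1cc(OS(=O)(=O)O)ccc1OS(=O)(=O)O | target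

Total step count: 19. Longest linear sequence: 16 steps (steps 1–7 and 11–19 from manool).

Steps most likely to fail

Step 13. Deprotonation of the C8′ cation may be unselective, with a methyl proton lost in place of H7′ so that the double bond ends up exocyclic. The fallback replaces the single kinetically controlled termination by a two-stage termination. It sets out from 22 and comes back at 23. The cascade is run as in step 13 and the olefin mixture, rich in the exocyclic C8′-methylidene isomer F1, is heated with RhCl3·3H2O (trivalent rhodium) in EtOH/CHCl3 at 70 °C. This metal hydride addition–elimination is known to move exocyclic methylenes into the ring on the less hindered CH2 side (here C7′) and should give 23; it has to be stopped before the tetrasubstituted C8′=C9′ isomer builds up.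

Step 12. Hydrogen transfer may not stay confined to the C1′=C2′ bond: the trisubstituted end of the diene may be attacked, or a second equivalent of diimide may over-reduce. The fallback makes the C1′–C2′ bond by sp3 alkylation, so that no extra alkene has to be reduced. It sets out from 11 and from the allylic bromide 18 and comes back at 22.
- Compound 11 is converted with Tf2O and 2,6-lutidine (CH2Cl2, −78 °C) into the epoxy triflate F2.
- Compound 18 is treated with PhSO2Na in DMF to give the C1′ allylic sulfone F3.
- F3 is lithiated (n-BuLi, THF, −78 °C) and alkylated by F2 to the coupled C1′ sulfone F4.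
- PdCl2(dppp)-catalysed displacement of the sulfinate by LiEt3BH (THF, 0 °C) removes the sulfonyl group and also reduces the C8 ketone, giving the 8-hydroxy epoxy diene F5.
- Dess–Martin oxidation of F5 returns 22.

The points to watch here are the allyl terminus at which hydride enters, since both termini are secondary, and the survival of the epoxide towards LiEt3BH.

Step 9. Allylic oxidation may occur at the wrong methyl group (the C8′ methyl of the internal alkene, which is not deactivated in 16) or run on to the enal. The fallback puts the oxygen in before the arene is attached, on commercial geranyl acetate, whose allylic acetate deactivates the 2,3-alkene. It sets out from 13 and comes back at 17.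
- SeO2/t-BuOOH on geranyl acetate gives (2E,6E)-8-hydroxygeranyl acetate F6.
- TBSCl/imidazole gives the silyl ether F7.
- K2CO3/MeOH gives the C1 alcohol F8.
- CBr4/PPh3 gives the allylic bromide F9.
- Alkylation of 15 (from 13 and n-BuLi) with F9 gives the silyl-protected ω-hydroxy geranyl arene F10.
- Bu4NF in THF returns 17.

Further compounds
F1 | step 13 | exocyclic C8′-methylidene isomer of 23 | C=C1CC[C@H]2[C@@](C)(CC[C@@H]3[C@@]4(C)CCCC(C)(C)[C@@H]4CCC3=O)[C@@H](O)CC[C@]2(C)[C@H]1Cc1cc(OC)ccc1OC
F2 | step 12 | epoxy triflate of 11 | O=S(=O)(OC[C@@H]1O[C@]1(C)CC[C@@H]1[C@@]2(C)CCCC(C)(C)[C@@H]2CCC1=O)C(F)(F)F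
F3 | step 12 | C1′ allylic phenyl sulfone of the geranyl arene | COc1ccc(OC)c(C/C=C(\C)CC/C=C(\C)CS(=O)(=O)c2ccccc2)c1
F4 | step 12 | coupled C1′ sulfone (both C1′ epimers) with epoxide and C8 ketone | COc1ccc(OC)c(C/C=C(\C)CC/C=C(\C)C(C[C@@H]2O[C@]2(C)CC[C@@H]2[C@@]3(C)CCCC(C)(C)[C@@H]3CCC2=O)S(=O)(=O)c2ccccc2)c1
F5 | step 12 | 8-hydroxy epoxy diene (8β-alcohol expected, either epimer serves) | COc1ccc(OC)c(C/C=C(\C)CC/C=C(\C)CC[C@@H]2O[C@]2(C)CC[C@@H]2[C@@]3(C)CCCC(C)(C)[C@@H]3CC[C@@H]2O)c1
F6 | step 9 | (2E,6E)-8-hydroxygeranyl acetate | CC(=O)OC/C=C(\C)CC/C=C(\C)CO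
F7 | step 9 | (2E,6E)-8-(tert-butyldimethylsilyloxy)geranyl acetate | CC(=O)OC/C=C(\C)CC/C=C(\C)CO[Si](C)(C)C(C)(C)C
F8 | step 9 | (2E,6E)-8-(tert-butyldimethylsilyloxy)-3,7-dimethylocta-2,6-dien-1-ol | OC/C=C(\C)CC/C=C(\C)CO[Si](C)(C)C(C)(C)C
F9 | step 9 | (2E,6E)-8-(tert-butyldimethylsilyloxy)geranyl bromide | BrC/C=C(\C)CC/C=C(\C)CO[Si](C)(C)C(C)(C)C
F10 | step 9 | tert-butyldimethylsilyl ether of 17 | COc1ccc(OC)c(C/C=C(\C)CC/C=C(\C)CO[Si](C)(C)C(C)(C)C)c1
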